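**Retrosynthetic overview**

1. All rings are purchased intact: (2S)-pinocembrin (1) supplies the chromanone and the only stereocentre; 5-bromosaligenin (2, as its acetonide 3) and saligenin (4, as its O-Boc carbonate 5) supply the five phenol rings. No ring is constructed.
2. "Dimer" salicyl alcohol 6 ⇐ o-quinone methide (o-QM) from 5 + aryl Grignard from 3. "Trimer" salicyl alcohol 8 ⇐ o-QM from bis-Boc 7 (made from 6) + the same Grignard. The Br in 3 fixes every chain CH2 para to a phenol oxygen.
3. Target 10 ⇐ 9 + o-QM from 8 at C6; 9 ⇐ 1 + o-QM from 6 at C8. Each A-ring C–CH2 bond is drawn as a formal inverse-demand oxa-[4+2] of the o-QM across an A-ring enol C=C, followed by ring-opening and re-aromatisation (net C-benzylation); no cycloadduct is isolated.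
4. Order: chain arms first (4 → 6 → 8), then the C8 arm, then the C6 arm. C2 is never touched and no base is used after 1 enters.

Assumption: natural (−)-(2S)-pinocembrin is bought enantiopure (ee checked by chiral HPLC) and is the sole source of chirality.

**Route**

Step 1
Reactants: 2, 5-bromo-2-hydroxybenzyl alcohol
Product: 3, 6-bromo-2,2-dimethyl-4H-1,3-benzodioxine
Conditions: 2,2-dimethoxypropane, p-TsOH·H2O (2 mol %), acetone, rt
Reagents that add atoms: 2,2-dimethoxypropane, COC(C)(C)OC
Why: Acid-catalysed transketalisation ties the phenol and benzylic OH into an acetonide, removing both acidic protons so the bromide para to the phenol oxygen can become a Grignard reagent. (3 is also catalogued; if bought, this step is skipped.)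

Step 2
Reactants: 4, 2-hydroxybenzyl alcohol (saligenin)
Product: 5, tert-butyl 2-(hydroxymethyl)phenyl carbonate
Conditions: Boc2O (1.05 equiv), i-Pr2NEt, DMAP (2 mol %), CH2Cl2, −10 → 0 °C
Reagents that add atoms: di-tert-butyl dicarbonate, CC(C)(C)OC(=O)OC(=O)OC(C)(C)C
Why: Chemoselective carbonate formation at the more acidic phenol (the amine base cannot form the alkoxide) gives a Pettus-type anionic o-QM precursor.

Step 3
Reactants: 3, 6-bromo-2,2-dimethyl-4H-1,3-benzodioxine (2.4 equiv); 5, tert-butyl 2-(hydroxymethyl)phenyl carbonate (1 equiv)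
Product: 6, 4-(2-hydroxybenzyl)-2-(hydroxymethyl)phenol ("dimer" salicyl alcohol)
Conditions: 3, Mg, THF → ArMgBr; add 5 at −78 °C → rt; then 2 M aq HCl/MeOH, rt, same pot
Reagents that add atoms: none
Why: Deprotonation of the benzylic OH triggers O→O Boc migration and β-elimination to the parent o-QM, which the second equivalent of ArMgBr traps by 1,4-addition; dilute acid then hydrolyses the non-isolated acetonide 2-[(2,2-dimethyl-4H-1,3-benzodioxin-6-yl)methyl]phenol.

Step 4
Reactants: 6, 4-(2-hydroxybenzyl)-2-(hydroxymethyl)phenol
Product: 7, tert-butyl 2-({4-[(tert-butoxycarbonyl)oxy]-3-(hydroxymethyl)phenyl}methyl)phenyl carbonate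
Conditions: Boc2O (2.1 equiv), i-Pr2NEt, DMAP (2 mol %), CH2Cl2, −10 → 0 °C
Reagents that add atoms: di-tert-butyl dicarbonate, CC(C)(C)OC(=O)OC(=O)OC(C)(C)C
Why: Phenol-selective carbonate formation as in step 2 arms the salicyl unit for o-QM release and masks the remote phenol; the primary alcohol stays free as the trigger.

Step 5
Reactants: 3, 6-bromo-2,2-dimethyl-4H-1,3-benzodioxine (3 equiv, as ArMgBr); 7, bis-Boc dimer (1 equiv)
Product: 8, 2-(hydroxymethyl)-4-{[2-hydroxy-5-(2-hydroxybenzyl)phenyl]methyl}phenol ("trimer" salicyl alcohol)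
Conditions: ArMgBr (from 3, Mg, THF), add 7 at −78 °C → rt; then K2CO3, MeOH, rt; then 2 M aq HCl, rt, same pot
Reagents that add atoms: none
Why: The same Boc-migration/elimination/1,4-addition cascade extends the chain by one ring with the new CH2 para to the masked phenol by construction; methanolysis removes the remaining aryl carbonate and acid removes the acetonide.

Step 6
Reactants: 1, (2S)-pinocembrin (2.5 equiv, excess recovered); 6, dimer salicyl alcohol (1 equiv)
Product: 9, (2S)-5,7-dihydroxy-8-{[2-hydroxy-5-(2-hydroxybenzyl)phenyl]methyl}-2-phenylchroman-4-one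
Conditions: ZnCl2 (1.5 equiv), 1,4-dioxane, 85 °C, 6 added over 4 h; chromatographic separation from the C6 isomer and bis-adduct
Reagents that add atoms: none
Why: Zn(II)-assisted dehydration of 6 gives an o-QM that the A-ring captures, formally an oxa-[4+2] (hetero-Diels–Alder) across the C7(OH)=C8 enol bond whose hemiketal adduct reopens and re-aromatises (net Friedel–Crafts/Michael benzylation). C8/C6 selectivity is expected to be modest, so the isomers are separated and assigned by HMBC from the chelated 5-OH; base-free conditions leave C2 (S) intact.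

Step 7
Reactants: 9, 8-substituted pinocembrin (1 equiv); 8, trimer salicyl alcohol (1.5 equiv)
Product: 10, sarmentosumin D, (2S)-5,7-dihydroxy-8-{[2-hydroxy-5-(2-hydroxybenzyl)phenyl]methyl}-6-({2-hydroxy-5-[2-hydroxy-5-(2-hydroxybenzyl)benzyl]phenyl}methyl)-2-phenylchroman-4-one
Conditions: ZnCl2 (1.5 equiv), 1,4-dioxane, 85 °C, 8 added over 6 h; Sephadex LH-20 then RP-HPLC
Reagents that add atoms: none
Why: The same o-QM capture (formal oxa-[4+2] across C5(OH)=C6, then re-aromatisation) now has only one A-ring C–H left, and that phloroglucinol carbon is far more nucleophilic than the monophenol rings. The stereocentre is not involved and stays (2S).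

**Compound list**

1 | (2S)-pinocembrin | O=C1C[C@@H](c2ccccc2)Oc2cc(O)cc(O)c21 | starting material
2 | 5-bromo-2-hydroxybenzyl alcohol | OCc1cc(Br)ccc1O | starting material
3 | 6-bromo-2,2-dimethyl-4H-1,3-benzodioxine | CC1(C)OCc2cc(Br)ccc2O1 | intermediate
4 | 2-hydroxybenzyl alcohol (saligenin) | OCc1ccccc1O | starting material
5 | tert-butyl 2-(hydroxymethyl)phenyl carbonate | CC(C)(C)OC(=O)Oc1ccccc1CO | intermediate
6 | 4-(2-hydroxybenzyl)-2-(hydroxymethyl)phenol | OCc1cc(Cc2ccccc2O)ccc1O | intermediate
7 | tert-butyl 2-({4-[(tert-butoxycarbonyl)oxy]-3-(hydroxymethyl)phenyl}methyl)phenyl carbonate | OCc1cc(Cc2ccccc2OC(=O)OC(C)(C)C)ccc1OC(=O)OC(C)(C)C | intermediate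
8 | 2-(hydroxymethyl)-4-{[2-hydroxy-5-(2-hydroxybenzyl)phenyl]methyl}phenol | OCc1cc(Cc2cc(Cc3ccccc3O)ccc2O)ccc1O | intermediate
9 | (2S)-5,7-dihydroxy-8-{[2-hydroxy-5-(2-hydroxybenzyl)phenyl]methyl}-2-phenylchroman-4-one | O=C1C[C@@H](c2ccccc2)Oc2c(Cc3cc(Cc4ccccc4O)ccc3O)c(O)cc(O)c21 | intermediate
10 | sarmentosumin D | O=C1C[C@@H](c2ccccc2)Oc2c(Cc3cc(Cc4ccccc4O)ccc3O)c(O)c(Cc3cc(Cc4cc(Cc5ccccc5O)ccc4O)ccc3O)c(O)c21 | target

**Totals**

Total steps: 7 (6 if 3 is purchased). Longest linear sequence: 5 (steps 1 → 3 → 4 → 5 → 7).

**Steps most likely to fail**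

- **Step 6 (C8 versus C6 regioselectivity, over-benzylation).** The first benzylation has little intrinsic bias, so up to half the material may go to the C6 isomer. Fallback: block C6 before coupling. Make the 7-O-TBS ether of 1, iodinate at C6 under 5-OH direction (BnMe3N·ICl2, CaCO3), desilylate with HF·pyridine, run the o-QM coupling (only C8 is open), then remove iodine reductively (Zn/AcOH) before step 7.
- **Step 7 (o-QM self-oligomerisation of 8, attack on chain phenols, possible ee erosion under ZnCl2/heat).** Fallback: replace o-QM capture with cross-coupling. Iodinate 9 at C6 (NIS; the only free A-ring position) and join it by Pd-catalysed sp2–sp3 Suzuki–Miyaura coupling to the benzylic pinacol boronate of O-acetylated 8, then remove the acetates by acid-catalysed methanolysis.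
- **Steps 4–5 (phenol-selective Boc protection of triol 6 and the o-QM/Grignard cascade on a substrate carrying a second aryl carbonate).** Fallback: abandon the anionic o-QM route for this bond. Peracetylate 6, convert 3 to its pinacol boronate (B2pin2, Pd(dppf)Cl2, KOAc), couple the benzylic acetate with the aryl boronate under Pd catalysis, and then deprotect globally (K2CO3/MeOH, then dilute HCl).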